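**Retrosynthetic overview**
- Ring D last: the C‑13–C‑16 bond by SmI2 ketyl–alkyne closure of an 8‑propargyl‑13‑ketone; the propargyl group by conjugate addition to a C‑ring enone (sets C‑8).
- The enone comes from Birch reduction and hydrolysis of an anisole, so ring C is bought as an arene (a 2‑bromo‑5‑methoxyphenylacetate).
- Rings A and B are made together in one pot: [5+1] double Michael annulation of the pimelate dianion onto a β‑tosyloxy‑α‑aryl acrylate (ring A), then enantioselective, desymmetrising Pd α‑arylation (ring B; sets C‑5 and C‑10).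
- C‑4 methylation, ester cleavage and C‑7 re‑esterification complete the substitution pattern.
- Ring order: C (arene) → A + B (one operation) → D.

Assumption: the SMILES is taken literally. It encodes a cis A/B ring fusion with the C‑10 CO2H on the face opposite the C‑4 CO2H (the C‑10 epimer of the natural 13‑hydroxy gibberellin 19,20‑dioic acid 7‑methyl ester framework), and that stereoisomer is the target.

Locants C‑1 to C‑20 in the text follow gibberellane numbering: C‑4 carries Me and CO2H (C‑19), C‑6 carries CO2Me (C‑7), C‑10 carries CO2H (C‑20), C‑13 carries OH, C‑16=C‑17 is the methylidene. This is a paper design; no step has been run.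

**Step 1**
Reactants: 1 heptanedioic acid (pimelic acid)
Product: 2 di‑tert‑butyl heptanedioate
Conditions: isobutene (excess), cat. H2SO4, CH2Cl2, sealed vessel, rt
Reagents that add atoms: isobutene (2‑methylpropene), C=C(C)C
Why: Acid‑catalysed addition of both carboxyl groups to isobutene gives tert‑butyl esters, chosen because they suppress Dieckmann/Claisen reactions in step 3 and can be cleaved later despite steric hindrance; no stereocentre.

**Step 2**
Reactants: 3 methyl 2‑(2‑bromo‑5‑methoxyphenyl)acetate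
Product: 5 methyl 2‑(2‑bromo‑5‑methoxyphenyl)‑3‑(tosyloxy)prop‑2‑enoate (E/Z mixture), via sodium formyl‑ester enolate 4 (not isolated)
Conditions: NaH (1.1 eq), HCO2Me, THF, 0 °C → rt; then TsCl, 0 °C
Reagents that add atoms: methyl formate, COC=O; p‑toluenesulfonyl chloride, Cc1ccc(cc1)S(=O)(=O)Cl
Why: Crossed Claisen C‑formylation of the arylacetate and O‑sulfonylation of the resulting enolate give a β‑sulfonyloxy acrylate whose β‑carbon (future C‑5) is a one‑carbon 1,1‑dielectrophile; no stereocentre, and either alkene isomer serves.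

**Step 3 (key step: rings A and B)**
Reactants: 2 di‑tert‑butyl heptanedioate; 5 methyl 2‑(2‑bromo‑5‑methoxyphenyl)‑3‑(tosyloxy)prop‑2‑enoate
Product: 8 (4aR,9aS)‑hexahydrofluorene triester (C‑4/C‑6 epimer mixture), via dilithium bis‑enolate 6 (not isolated), via lithium enolate of cyclohexane triester 7 (not isolated)
Conditions: LDA (2.2 eq), THF, −78 °C (inverse addition of 2); 5, −78 → −20 °C; LDA (2.2 eq), −78 °C; Pd(dba)2 (5 mol%), DTBM‑SEGPHOS (6 mol%; the ligand hand that gives (4aR,9aS)‑8 is fixed by screening), toluene, 50 °C; AcOH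
Reagents that add atoms: none
Why: Proposed new method: the 1,5‑bis‑enolate adds to the β‑carbon of 5, tosylate is expelled, and the second enolate closes ring A by 6‑exo‑trig Michael addition onto the new α‑aryl acrylate (a [5+1] annulation; closest known types are annulations of diester dianions with 1,1‑dielectrophiles and double Michael additions of tethered carbon diacids to alkynones), after which excess base gives an achiral tris‑enolate whose two ester enolates are enantiotopic, and the chiral Pd catalyst couples the aryl bromide with one of them (closest known type: Pd‑catalysed intramolecular α‑arylation of ester and amide enolates to quaternary centres, including enantioselective oxindole syntheses), so that ring B, quaternary C‑10 and C‑5 are set together with a necessarily cis ring fusion because the aryl group is tethered through C‑5.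

**Step 4**
Reactants: 8 (4aR,9aS)‑hexahydrofluorene triester
Product: 9 (1R,4aR,9S,9aR)‑1‑methyl hexahydrofluorene triester
Conditions: LDA (2.2 eq), THF/DMPU, −78 → −40 °C; MeI (1.05 eq), −78 °C; MeOH, rt; AcOH
Reagents that add atoms: iodomethane, CI
Why: In this dianion alkylation the second‑formed, non‑delocalised C‑4 ester enolate is much more nucleophilic than the benzylic C‑6 enolate and is methylated first, with MeI approaching anti to the C‑5–C‑6 bond (ring B) so that the methyl group ends up cis to H‑5, and methoxide then equilibrates the C‑6 ester to the position trans to the new quaternary C‑4.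

**Step 5**
Reactants: 9 (1R,4aR,9S,9aR)‑1‑methyl hexahydrofluorene triester
Product: 10 (1R,4aR,9S,9aR)‑7‑methoxy‑1‑methyl‑hexahydrofluorene‑1,4a,9‑tricarboxylic acid
Conditions: 6 M HCl, 1,4‑dioxane, 95 °C
Reagents that add atoms: water, O
Why: Acid cleaves the two hindered tert‑butyl esters by alkyl–oxygen fission and hydrolyses the unhindered methyl ester, the aryl methyl ether survives, and no stereocentre is created (C‑6 stays in its thermodynamic configuration).

**Step 6**
Reactants: 10 aromatic triacid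
Product: 12 (1R,4aS,4bR,9S,9aR)‑7‑oxo enone triacid, via Birch dienol ether triacid 11 (not isolated)
Conditions: Li (12 eq), NH3(l), THF, t‑BuOH, −78 → −33 °C; evaporate NH3; 1 M HCl, THF–H2O, 0 °C → rt, short contact time
Reagents that add atoms: water, O
Why: Birch reduction of the anisole ring, run on the tricarboxylate so that no carbonyl group is reduced, gives the 2,5‑dihydroanisole that keeps the tetrasubstituted C‑8=C‑9 bond, and mild acid then hydrolyses the enol ether and moves the double bond into conjugation with the ketone rather than the ester (as in Hagemann's ester), with C‑9 protonated under kinetic control on the convex face of the cis‑fused A/B system, the face carrying H‑5 and the C‑20 CO2H, which can relay the proton.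

**Step 7**
Reactants: 12 enone triacid
Product: 13 (1R,4aS,4bR,9S,9aR)‑9‑methoxycarbonyl enone diacid
Conditions: TMSCHN2 (1.05 eq), PhMe–MeOH 4:1, −20 °C
Reagents that add atoms: (trimethylsilyl)diazomethane, C[Si](C)(C)C=[N+]=[N-]
Why: Diazoalkane esterification follows acidity and access, so one equivalent selects the C‑7 acid (on a CH carbon, vinylogous β‑keto acid) over the two α‑quaternary acids at C‑4 and C‑10, and the neutral conditions leave C‑6 and C‑9 untouched.

**Step 8**
Reactants: 13 enone diacid monoester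
Product: 14 (1R,4aS,4bR,8aS,9S,9aR)‑8a‑propargyl‑7‑ketone
Conditions: TiCl4 (3.5 eq), allenyl‑SnBu3 (2 eq), CH2Cl2, −78 → −40 °C; H2O
Reagents that add atoms: allenyltributylstannane, C=C=C[Sn](CCCC)(CCCC)CCCC
Why: Lewis‑acid‑mediated conjugate propargylation (Sakurai‑type SE2′ reaction of the allenylstannane with the TiCl4‑activated enone) builds the C‑8 quaternary centre, and stereoelectronically preferred axial attack from the face of H‑9 gives the cis‑fused B/C hydrindanone, so C‑15 enters on the convex face shared by H‑9, C‑20 and the C‑6 ester.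

**Step 9**
Reactants: 14 propargyl ketone
Product: 15 target, (4R,5R,6S,8S,9R,10S,13S)‑13‑hydroxy‑16‑methylidene 7‑methyl ester 19,20‑diacid
Conditions: SmI2 (8 eq), HMPA, t‑BuOH, THF, 0 °C → rt
Reagents that add atoms: none
Why: SmI2/HMPA ketyl–alkyne radical cyclisation (5‑exo‑dig) forms C‑13–C‑16 and the vinyl radical is reduced and protonated to the exocyclic methylene, while the bridgehead carbinol can only form on the face of the propargyl group, so C‑13 follows from C‑8.

**Compound list**
Descriptor changes between 8 and 9 (C‑9a) and between 11 and 12 (C‑4a) are CIP priority effects, not inversions.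

1 | heptanedioic acid (pimelic acid) | OC(=O)CCCCCC(=O)O | starting material
2 | di‑tert‑butyl heptanedioate | CC(C)(C)OC(=O)CCCCCC(=O)OC(C)(C)C | intermediate
3 | methyl 2‑(2‑bromo‑5‑methoxyphenyl)acetate | COC(=O)Cc1cc(OC)ccc1Br | starting material
4 | sodium 2‑(2‑bromo‑5‑methoxyphenyl)‑3‑methoxy‑3‑oxoprop‑1‑en‑1‑olate | [Na+].[O-]C=C(C(=O)OC)c1cc(OC)ccc1Br | intermediate (not isolated)
5 | methyl 2‑(2‑bromo‑5‑methoxyphenyl)‑3‑(tosyloxy)prop‑2‑enoate, E/Z mixture | COC(=O)C(=COS(=O)(=O)c1ccc(C)cc1)c1cc(OC)ccc1Br | intermediate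
6 | dilithium 1,7‑di‑tert‑butoxyhepta‑1,6‑diene‑1,7‑diolate (bis‑enolate of 2) | [Li+].[Li+].CC(C)(C)OC([O-])=CCCCC=C([O-])OC(C)(C)C | intermediate (not isolated)
7 | lithium enolate (at the arylacetate carbon) of 1,3‑di‑tert‑butyl 2‑[1‑(2‑bromo‑5‑methoxyphenyl)‑2‑methoxy‑2‑oxoethyl]cyclohexane‑1,3‑dicarboxylate; deprotonated further in situ | [Li+].COC([O-])=C(c1cc(OC)ccc1Br)C1C(C(=O)OC(C)(C)C)CCCC1C(=O)OC(C)(C)C | intermediate (not isolated)
8 | 1,4a‑di‑tert‑butyl 9‑methyl (4aR,9aS)‑7‑methoxy‑1,2,3,4,4a,9a‑hexahydro‑9H‑fluorene‑1,4a,9‑tricarboxylate; cis‑fused, C‑1 and C‑9 epimer mixtures (gibberellane C‑4, C‑6) | c23cc(OC)ccc2[C@@]1(C(=O)OC(C)(C)C)CCCC(C(=O)OC(C)(C)C)[C@H]1C3C(=O)OC | intermediate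
9 | 1,4a‑di‑tert‑butyl 9‑methyl (1R,4aR,9S,9aR)‑7‑methoxy‑1‑methyl‑1,2,3,4,4a,9a‑hexahydro‑9H‑fluorene‑1,4a,9‑tricarboxylate | c23cc(OC)ccc2[C@@]1(C(=O)OC(C)(C)C)CCC[C@@](C)(C(=O)OC(C)(C)C)[C@H]1[C@@H]3C(=O)OC | intermediate
10 | (1R,4aR,9S,9aR)‑7‑methoxy‑1‑methyl‑1,2,3,4,4a,9a‑hexahydro‑9H‑fluorene‑1,4a,9‑tricarboxylic acid | c23cc(OC)ccc2[C@@]1(C(=O)O)CCC[C@@](C)(C(=O)O)[C@H]1[C@@H]3C(=O)O | intermediate
11 | (1R,4aR,9S,9aR)‑7‑methoxy‑1‑methyl‑1,2,3,4,4a,5,8,9a‑octahydro‑9H‑fluorene‑1,4a,9‑tricarboxylic acid | C23CC(OC)=CCC=2[C@@]1(C(=O)O)CCC[C@@](C)(C(=O)O)[C@H]1[C@@H]3C(=O)O | intermediate (not isolated)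
12 | (1R,4aS,4bR,9S,9aR)‑1‑methyl‑7‑oxo‑1,2,3,4,4a,4b,5,6,7,9a‑decahydro‑9H‑fluorene‑1,4a,9‑tricarboxylic acid | C23=CC(=O)CC[C@H]2[C@@]1(C(=O)O)CCC[C@@](C)(C(=O)O)[C@H]1[C@@H]3C(=O)O | intermediate
13 | (1R,4aS,4bR,9S,9aR)‑9‑(methoxycarbonyl)‑1‑methyl‑7‑oxo‑1,2,3,4,4a,4b,5,6,7,9a‑decahydro‑9H‑fluorene‑1,4a‑dicarboxylic acid | C23=CC(=O)CC[C@H]2[C@@]1(C(=O)O)CCC[C@@](C)(C(=O)O)[C@H]1[C@@H]3C(=O)OC | intermediate
14 | (1R,4aS,4bR,8aS,9S,9aR)‑9‑(methoxycarbonyl)‑1‑methyl‑7‑oxo‑8a‑(prop‑2‑yn‑1‑yl)dodecahydro‑1H‑fluorene‑1,4a‑dicarboxylic acid | C#CC[C@]23CC(=O)CC[C@H]2[C@@]1(C(=O)O)CCC[C@@](C)(C(=O)O)[C@H]1[C@@H]3C(=O)OC | intermediate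
15 | (4R,5R,6S,8S,9R,10S,13S)‑13‑hydroxy‑7‑methoxy‑7‑oxogibb‑16‑ene‑19,20‑dioic acid (gibberellane numbering; A/B cis) | C=C1C[C@]23C[C@@]1(O)CC[C@H]2[C@@]1(C(=O)O)CCC[C@@](C)(C(=O)O)[C@H]1[C@@H]3C(=O)OC | target

**Totals**
Total steps: 9. Longest linear sequence: 8 (3 → 15 through steps 2–9; the pimelate branch is equally long).

**Three steps most likely to fail**

Step 3. The dianion annulation may be diverted (attack at sulfur, proton transfer), or the arylation may give low ee or β‑hydride elimination. The fallback sets out from 2 and 5 and drops the asymmetric catalysis. Only the [5+1] stage is run and quenched to isolate the neutral cyclohexane triester F1. Ring B is then closed without palladium by an aryne cyclisation (LiTMP, THF, −78 → 0 °C; the ester enolate adds to the benzyne formed from the aryl bromide), which gives the racemic cis‑fused triester F2. Methylation as in step 4 gives the racemic methylated triester F3, whose enantiomers are separated by preparative chiral SFC. The route is rejoined at 9.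

Step 6. The C‑9 hydrogen must arrive on the C‑20 face; kinetic protonation may give a poor ratio, and longer acid contact will equilibrate it. The fallback sets out from 13 as a C‑9 epimer mixture and replaces protonation by a directed hydrogenation. Dehydrogenation with chloranil (t‑BuOH, reflux) gives the 8(14),9(11)‑dienone F4; it must be checked that unsaturation does not go towards C‑6. Hydrogenation with a cationic Rh catalyst ([Rh(nbd)(dppb)]BF4 under hydrogen gas), directed by the C‑20 carboxylate, then delivers H‑9 from the C‑20 face. The route is rejoined at 13 as a single C‑9 epimer.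

Step 8. The allenylstannane may be too unreactive towards the hindered β,β‑disubstituted enone, or the free acids and neighbouring C‑6 ester may erode yield and face selectivity. The fallback sets out from 13 and changes both the nucleophile and the ring‑D closure. Hosomi–Sakurai addition of (2‑bromoallyl)trimethylsilane with TiCl4 gives the 2‑bromoallyl ketone F5. Intramolecular Nozaki–Hiyama–Kishi cyclisation (CrCl2, cat. NiCl2, DMF) then forms C‑13–C‑16 with the bridgehead hydroxyl and the methylidene in place. The route is rejoined at 15; compound 14 and step 9 are bypassed.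

**Further compounds**
F1 | step 3 | 1,3‑di‑tert‑butyl 2‑[1‑(2‑bromo‑5‑methoxyphenyl)‑2‑methoxy‑2‑oxoethyl]cyclohexane‑1,3‑dicarboxylate (diastereomer mixture) | COC(=O)C(c1cc(OC)ccc1Br)C1C(C(=O)OC(C)(C)C)CCCC1C(=O)OC(C)(C)C
F2 | step 3 | racemic cis‑fused 1,4a‑di‑tert‑butyl 9‑methyl 7‑methoxy‑1,2,3,4,4a,9a‑hexahydro‑9H‑fluorene‑1,4a,9‑tricarboxylate (racemic 8) | COC(=O)C1c2cc(OC)ccc2C2(C(=O)OC(C)(C)C)CCCC(C(=O)OC(C)(C)C)C12
F3 | step 3 | racemic 1,4a‑di‑tert‑butyl 9‑methyl 7‑methoxy‑1‑methyl‑1,2,3,4,4a,9a‑hexahydro‑9H‑fluorene‑1,4a,9‑tricarboxylate (racemic 9) | COC(=O)C1c2cc(OC)ccc2C2(C(=O)OC(C)(C)C)CCCC(C)(C(=O)OC(C)(C)C)C12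
F4 | step 6 | (1R,4aR,9S,9aR)‑9‑(methoxycarbonyl)‑1‑methyl‑7‑oxo‑1,2,3,4,4a,6,7,9a‑octahydro‑9H‑fluorene‑1,4a‑dicarboxylic acid (8(14),9(11)‑dienone) | C23=CC(=O)CC=C2[C@@]1(C(=O)O)CCC[C@@](C)(C(=O)O)[C@H]1[C@@H]3C(=O)OC
F5 | step 8 | (1R,4aS,4bR,8aR,9S,9aR)‑8a‑(2‑bromoprop‑2‑en‑1‑yl)‑9‑(methoxycarbonyl)‑1‑methyl‑7‑oxododecahydro‑1H‑fluorene‑1,4a‑dicarboxylic acid | C=C(Br)C[C@]23CC(=O)CC[C@H]2[C@@]1(C(=O)O)CCC[C@@](C)(C(=O)O)[C@H]1[C@@H]3C(=O)OC
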